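## Structural features

Selaginellin is built on one benzene core (ring A) with four contiguous carbon substituents. C1 carries the exocyclic methide carbon of a p-quinone methide, which also holds a 4-hydroxyphenyl ring. C2 carries a second 4-hydroxyphenyl ring, C5 a hydroxymethyl group and C6 a (4-hydroxyphenyl)ethynyl group, while C3 and C4 carry hydrogen. There is no stereocentre, so no stereocentres stand next to each other, and the methide double bond has no E/Z isomerism because the quinone ring and the phenol ring on that carbon interconvert by proton shift. The fragile parts are the quinone methide (the dehydrated form of a triarylcarbinol, a triarylmethyl cation in acid), the electron-rich diarylalkyne lying ortho both to that carbon and to a benzylic alcohol, and three free phenols. The real difficulty is the 1,2,3,4-substitution of ring A: C1 and C6 are each flanked on both sides, and the C1 substituent is a fully substituted, ionisable carbon, so substitution on a preformed benzene would meet steric and regiochemical problems at once. The key step uses two features: C3 and C4 are bare like the carbons of acetylene, and the oxygen of the carbinol form of the methide carbon is three bonds from C6, so one silicon atom can join O to C6. Ring A then arises from the alkynes C1≡C2 and C5≡C6, held by the C–O–Si tether, plus acetylene; the silicon left on C6 is the handle for the arylethynyl group and the Si–O bond gives back the carbinol.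

## Logic of the disconnections

**20 ⇒ 19.** The C=C bond between the methide carbon and the quinone ring of 20, and its four O–H bonds, are traced back to 19, a tertiary carbinol with three phenol acetals and a benzylic silyl ether. A 4-hydroxyphenyl carbinol loses water to the quinone methide under the same acid that removes these groups. This keeps the electrophilic quinone methide and the acidic phenols out of every earlier step. The forward step must be mild enough to spare the alkyne and the benzylic alcohol beside it.

**19 ⇒ 18 + 5.** The bond between C6 and its alkyne carbon is cut, giving 18 (C6–OTf) and 5. The arylethynyl group must come after ring formation, because a third alkyne in the cyclotrimerisation substrate would compete for the metallacycle. One of the four ring A substituents becomes a building block that is used twice. The forward coupling must work at a carbon flanked on both sides and next to a free tertiary alcohol.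

**18 ⇒ 17 ⇒ 16.** The S–O bond of 18 leads to 17 (C6–OH), and the C6–O bond and carbinol O–H of 17 are traced to the C6–Si and O–Si bonds of 16. An aryl–silicon bond with an alkoxy group on silicon is a masked phenol, so both bonds of the temporary tether are used productively. The C1 and C6 substituents become the two ends of one five-membered ring. The forward oxidation must succeed at a crowded silicon without protodesilylation, and the sulfonylation must pick the phenol over the ionisable tertiary alcohol.

**16 ⇒ 14 + 15.** Three ring A bonds are cut together: C1–C6, C2–C3 and C4–C5. This gives 14, in which C1≡C2 and C5≡C6 are joined by the C–O–Si tether, and 15, which supplies C3 and C4. Every substituent of ring A is then placed by the connectivity of an open-chain compound, with no regiochemical choice. The forward step must favour the cross-reaction over self-reaction of 14 and trimerisation of 15.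

**14 ⇒ 5 + 7 + 11.** The bond between the carbinol carbon and C1, and the O–Si bond, are cut. The carbinol carbon is the carbonyl carbon of a diaryl ketone that cannot enolise, and the alkoxide from the addition is itself the nucleophile for silicon, so the ionisation-prone free propargylic alcohol is never handled. Three pieces of similar size are joined in one flask. The forward step needs silylation of a hindered tertiary alkoxide, and 14 must be kept from acid.

**11 ⇒ 8 + 9.** The Si–C(sp) bond is cut. Both pieces are commercial. The forward step must stop at monosubstitution on silicon, which an excess of 9 secures.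

**5 ⇒ 4 ⇒ 2 + 3.** The aryl–alkyne bond is cut, with a silyl cap on the alkyne. This is the standard way to a terminal arylalkyne, and it only requires that the cap come off under base.

**2 ⇒ 1 and 7 ⇒ 6.** The O–CH2 bonds of the acetals are cut. The acetal is chosen because it survives organolithium, base, peroxide, palladium and rhodium and falls in the acid of the last step.

## Other disconnections considered

**Alternative 1:** The cut goes through C4–C5 and C1–C2 of ring A. In the forward direction TiCl4 would promote a formal [3+3] cyclocondensation of the 1,3-bis(silyloxy)diene A2 with the 3-silyloxy enone A3. The diene terminus (C5) would add to the silyloxy-bearing C4, the central diene carbon (C1) would close onto the aryl ketone carbon (C2) in a Mukaiyama aldol step, and loss of silanol and water would give the salicylate A1.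
- In its favour: ring A comes from two small acyclic partners without a precious metal or a gas. The polarity of A2 and A3 fixes the regiochemistry as firmly as the tether does in the chosen plan, which makes it the equal on that point. C6 arrives directly as a phenol, so no Tamao oxidation is needed before triflation, which makes it the better on that point.
- Against it here: A2 carries a silyloxy group β to the carbon that must be deprotonated when it is made, which invites elimination. The Lewis acid may cleave silyl ethers. Above all, the C1 ester of A1 would have to accept two aryl nucleophiles while flanked by the C2 aryl group and the C6 substituent.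
- Comparison: in structure both plans place all four substituents by construction. In mechanism the chosen plan builds the crowded carbinol first, from an unhindered diaryl ketone, and closes ring A around it, whereas this alternative closes ring A first and then must force the carbinol into the most hindered position. In step economy the two should be close, since what is saved at C6 is spent on A2, A3 and the aryl additions.

**Alternative 2:** The cut removes the C5–CO2Me and C6–alkynyl bonds of the benzoate A4 and leads back to the aryl iodide A5. In the forward Catellani reaction zerovalent palladium (from Pd(OAc)2 and a triarylphosphine) would insert into the C6–I bond of A5. Norbornene would relay the metal to C5 through an aryl–norbornyl palladacycle, dimethyl dicarbonate A6 would deliver the methoxycarbonyl group there, and after norbornene extrusion the C6 arylpalladium would be captured by alkyne 5 with Cs2CO3 as base.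
- In its favour: the two bonds at the most crowded positions, among them the C6–alkyne bond that costs the chosen plan three steps, would be made in one operation. A5 has the ortho substituent this reaction type needs. The methide carbon travels at the unreactive triarylmethane level. On step count this is the better plan on paper.
- Against it here: the ortho substituent is a diarylmethyl group whose aryl C–H bonds lie within reach of the C6 arylpalladium, so cyclopalladation to a 9-arylfluorene can compete with norbornene insertion. A6 is a weaker and more base-sensitive acyl donor than the anhydrides usual in ortho acylation, and it must react with the divalent palladium of the palladacycle faster than 5 couples directly at C6. Afterwards the ester of A4 must be reduced and the triarylmethane C–H oxidised in the presence of an electron-rich alkyne and a benzylic alcohol.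
- Comparison: in structure A4 maps onto 20 as well as 16 does. In mechanism the alternative depends on selectivity among several C–H bonds and three coupling partners, whereas the chosen plan needs only cross-selectivity of a tethered cyclotrimerisation. The chosen plan is longer but rests on safer individual steps.

**Alternative 3:** The cut is the C3–C4 bond. Heating the 3,4-bis(vinyl)butenolide A8 would bring about thermal, disrotatory 6π-electrocyclisation of the triene C4=C5–C6=C1–C2=C3 to the cyclohexa-1,3-diene A7. A7 is a 5,6-dihydrophthalide: its two sp3 carbons are C3 and C4 of ring A, which are C5 and C6 in phthalide numbering, so the locants 6,7 would not fit its connectivity. Dehydrogenation would give the phthalide A9. Its lactone carbon would then have to become the first alkyne carbon (reduction to the lactol, one-carbon homologation to the ethynyl carbinol, Sonogashira coupling with 2) before the acid step.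
- In its favour: no metal or gas is needed in ring formation, and there is no regiochemical or stereochemical question, which makes it the equal of the chosen plan. The carbinol carbon is locked as a lactone that cannot ionise, which is more robust than 17 to 19. The final Sonogashira coupling would have its oxidative addition at unhindered 2 rather than at a crowded C6 triflate. On the last two points it is the better plan.
- Against it here: both vinyl groups of A8 are 1,1-disubstituted and one stands beside the gem-diaryl carbon, so the reactive s-cis,s-cis conformer is strained. Ring closure would need temperatures at which styrene-type dienes polymerise and hydrogen shifts move the diene. Making A8 needs two different vinyl groups on adjacent carbons. Aromatisation and the lactone-to-alkyne conversion add redox and homologation steps.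
- Comparison: in structure both plans fix every position of ring A. In mechanism the pericyclic step is predictable but sterically penalised, whereas the metal-templated step tolerates substituted termini. In step economy the alternative should be clearly longer.

Key step: step 7

Remarks on the chemistry:
- The structure defines no stereocentre and no axial configuration, so none is controlled.
- The C5 arm is carried as a tert-butyldimethylsilyl ether rather than a fourth MOM acetal. An alkyl MOM ether would be the slowest group to cleave and would set the acidity of the last step, whereas a primary silyl ether falls with the aryl acetals under mild acid. Compound 8 is commercial, which saves one protection step. The skeleton of the diyne, the tether and the bonds formed in the key step are unchanged.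
- Silicon keeps two methyl groups, because bulkier groups would slow the oxidation at the crowded C6 silicon in step 8. In return, 14 is not chromatographed on untreated silica.

## Route

Step 1
Reactants: 1 4-iodophenol
Product: 2 1-iodo-4-(methoxymethoxy)benzene
Conditions: MOMCl, i-Pr2NEt, CH2Cl2, 0 °C to rt
Reagents that add atoms: chloromethyl methyl ether, COCCl
Why: O-alkylation of the phenol by the reactive α-chloro ether under amine base gives the mixed acetal; the MOM group resists n-BuLi, amines, palladium, rhodium and basic peroxide and falls in the final acid step.

Step 2
Reactants: 2 1-iodo-4-(methoxymethoxy)benzene; 3 ethynyltrimethylsilane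
Product: 4 {[4-(methoxymethoxy)phenyl]ethynyl}trimethylsilane
Conditions: PdCl2(PPh3)2 (cat.), CuI (cat.), Et3N, THF, rt
Reagents that add atoms: none
Why: Sonogashira coupling (oxidative addition of the aryl iodide to zerovalent palladium, transmetalation from the copper acetylide, reductive elimination); the silyl cap prevents double arylation.

Step 3
Reactants: 4 {[4-(methoxymethoxy)phenyl]ethynyl}trimethylsilane
Product: 5 1-ethynyl-4-(methoxymethoxy)benzene
Conditions: K2CO3 (cat.), MeOH, rt
Reagents that add atoms: none
Why: Methoxide-catalysed protodesilylation of the alkynylsilane; the aryl acetal is inert to base.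

Step 4
Reactants: 6 4,4'-dihydroxybenzophenone
Product: 7 bis[4-(methoxymethoxy)phenyl]methanone
Conditions: MOMCl, i-Pr2NEt, DMF, 0 °C to rt
Reagents that add atoms: chloromethyl methyl ether, COCCl
Why: The same O-alkylation on both phenols; the diaryl ketone has no α-hydrogen and is untouched.

Step 5
Reactants: 8 tert-butyldimethyl(prop-2-yn-1-yloxy)silane; 9 dichlorodimethylsilane
Product: 11 tert-butyl({3-[chloro(dimethyl)silyl]prop-2-yn-1-yl}oxy)dimethylsilane, via lithium acetylide 10 (not isolated)
Conditions: n-BuLi, THF, −78 °C; inverse addition to 9 (excess), −78 °C to rt; evaporation, bulb-to-bulb distillation under argon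
Reagents that add atoms: none
Why: Deprotonation of the terminal alkyne and nucleophilic substitution at silicon; inverse addition into excess 9 limits the reaction to one Si–Cl bond, and the volatile excess is removed in vacuum.

Step 6
Reactants: 5 1-ethynyl-4-(methoxymethoxy)benzene; 7 bis[4-(methoxymethoxy)phenyl]methanone; 11 tert-butyl({3-[chloro(dimethyl)silyl]prop-2-yn-1-yl}oxy)dimethylsilane
Product: 14 ({1,1-bis[4-(methoxymethoxy)phenyl]-3-[4-(methoxymethoxy)phenyl]prop-2-yn-1-yl}oxy)[3-(tert-butyldimethylsilyloxy)prop-1-yn-1-yl]dimethylsilane (the tethered 1,6-diyne), via lithium arylacetylide 12 (not isolated), via lithium alkoxide 13 (not isolated)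
Conditions: n-BuLi, THF, −78 °C; 7, −78 to 0 °C; 11, 0 °C to rt; aq NaHCO3 work-up, filtration through Et3N-deactivated silica
Reagents that add atoms: none
Why: 1,2-Addition of a lithium acetylide to a non-enolisable diaryl ketone, then O-silylation of the tertiary alkoxide by the chlorosilane; trapping in the flask avoids isolating a propargylic alcohol that ionises easily (Meyer–Schuster rearrangement).

Step 7
Reactants: 14 the tethered 1,6-diyne; 15 acetylene
Product: 16 7-{[tert-butyl(dimethyl)silyl]oxymethyl}-1,1-dimethyl-3,3,4-tris[4-(methoxymethoxy)phenyl]-1,3-dihydro-2,1-benzoxasilole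
Conditions: RhCl(PPh3)3 (10 mol%), acetylene (1 atm), toluene, 60 °C, slow addition of 14
Reagents that add atoms: none
Why: RhCl(PPh3)3 loses a phosphine, binds both alkynes of 14 and couples them oxidatively (monovalent rhodium becoming trivalent) to a rhodacyclopentadiene; this cyclometallation forms C1–C6 and closes the five-membered oxasilole (C1, carbinol carbon, O, Si, C6). Acetylene then coordinates and inserts into a Rh–C bond, and reductive elimination makes the last bond, so that C2–C3 and C4–C5 close the six-membered ring A and monovalent rhodium is released. The closest known reaction type is the RhCl(PPh3)3-catalysed [2+2+2] cycloaddition of tethered 1,6-diynes, including alkynylsilyl ethers of propargylic alcohols, with acetylene. No stereocentre is formed. The step needs chemoselectivity for the cross-reaction over dimerisation of 14 and trimerisation of 15: the gem-diaryl carbon in the tether favours the folded conformer and fast intramolecular metallacycle formation, both alkyne termini of 14 are substituted so a second molecule of 14 inserts far more slowly than the small 15, and 15 is in excess while 14 is added slowly. There is no regiochemical choice, because the tether decides which alkyne carbons are joined and 15 is symmetric. The acetals, the silyl ether and the tertiary C–O–Si link are inert to the neutral catalyst.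

Step 8
Reactants: 16 the benzoxasilole
Product: 17 2-{hydroxybis[4-(methoxymethoxy)phenyl]methyl}-6-{[tert-butyl(dimethyl)silyl]oxymethyl}-3-[4-(methoxymethoxy)phenyl]phenol
Conditions: H2O2 (30% aq), KHCO3, THF/MeOH 1:1, rt to 45 °C; aq Na2S2O3 quench
Reagents that add atoms: hydrogen peroxide, OO
Why: Tamao oxidation: hydroperoxide adds to the cyclic alkoxysilane (the ring oxygen supplies the heteroatom activation), the aryl group shifts from silicon to oxygen, and hydrolysis of both Si–O bonds frees the C6 phenol and the tertiary carbinol; bicarbonate conditions spare the acetals and the silyl ether.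

Step 9
Reactants: 17 the phenol carbinol
Product: 18 2-{hydroxybis[4-(methoxymethoxy)phenyl]methyl}-6-{[tert-butyl(dimethyl)silyl]oxymethyl}-3-[4-(methoxymethoxy)phenyl]phenyl trifluoromethanesulfonate
Conditions: PhNTf2, Et3N, DMAP (cat.), CH2Cl2, 0 °C to rt
Reagents that add atoms: N-phenylbis(trifluoromethanesulfonimide), O=S(=O)(N(c1ccccc1)S(=O)(=O)C(F)(F)F)C(F)(F)F
Why: O-sulfonylation of the phenol by a mild triflyl donor; the tertiary alcohol is not deprotonated by Et3N and is not attacked, which avoids the ionisation that triflic anhydride would cause.

Step 10
Reactants: 18 the aryl triflate; 5 1-ethynyl-4-(methoxymethoxy)benzene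
Product: 19 {3-{[tert-butyl(dimethyl)silyl]oxymethyl}-6-[4-(methoxymethoxy)phenyl]-2-{[4-(methoxymethoxy)phenyl]ethynyl}phenyl}bis[4-(methoxymethoxy)phenyl]methanol
Conditions: Pd(PPh3)4 (cat.), CuI (cat.), Et3N/DMF 1:4, 70 °C, degassed, slow addition of 5
Reagents that add atoms: none
Why: Sonogashira coupling of an aryl triflate; a polar solvent and heating drive oxidative addition at the di-ortho-substituted carbon, and slow addition of 5 limits its oxidative dimerisation.

Step 11
Reactants: 19 the protected carbinol
Product: 20 selaginellin, 4-{[3-(hydroxymethyl)-2-[(4-hydroxyphenyl)ethynyl]-6-(4-hydroxyphenyl)phenyl](4-hydroxyphenyl)methylidene}cyclohexa-2,5-dien-1-one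
Conditions: HCl (conc., few equiv), MeOH/THF 3:1, rt to 40 °C; then aq NaHCO3 to neutral
Reagents that add atoms: none
Why: Acid-catalysed methanolysis removes the three aryl acetals and the primary silyl ether; the carbinol ionises to a triarylmethyl cation stabilised by two para oxygens and, on neutralisation, loses a phenolic proton to give the quinone methide (fuchsone formation); no stereocentre or double-bond geometry is at stake because the two rings on the methide carbon are equivalent.

## Compound list

1 | 4-iodophenol | Oc1ccc(I)cc1 | starting material
2 | 1-iodo-4-(methoxymethoxy)benzene | COCOc1ccc(I)cc1 | intermediate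
3 | ethynyltrimethylsilane | C#C[Si](C)(C)C | starting material
4 | {[4-(methoxymethoxy)phenyl]ethynyl}trimethylsilane | COCOc1ccc(C#C[Si](C)(C)C)cc1 | intermediate
5 | 1-ethynyl-4-(methoxymethoxy)benzene | COCOc1ccc(C#C)cc1 | intermediate
6 | 4,4'-dihydroxybenzophenone | O=C(c1ccc(O)cc1)c1ccc(O)cc1 | starting material
7 | bis[4-(methoxymethoxy)phenyl]methanone | COCOc1ccc(cc1)C(=O)c1ccc(OCOC)cc1 | intermediate
8 | tert-butyldimethyl(prop-2-yn-1-yloxy)silane | C#CCO[Si](C)(C)C(C)(C)C | starting material
9 | dichlorodimethylsilane | C[Si](C)(Cl)Cl | starting material
10 | [3-(tert-butyldimethylsilyloxy)prop-1-yn-1-yl]lithium | [Li]C#CCO[Si](C)(C)C(C)(C)C | intermediate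
11 | tert-butyl({3-[chloro(dimethyl)silyl]prop-2-yn-1-yl}oxy)dimethylsilane | CC(C)(C)[Si](C)(C)OCC#C[Si](C)(C)Cl | intermediate
12 | {[4-(methoxymethoxy)phenyl]ethynyl}lithium | [Li]C#Cc1ccc(OCOC)cc1 | intermediate
13 | lithium 1,1,3-tris[4-(methoxymethoxy)phenyl]prop-2-yn-1-olate | [Li]OC(C#Cc1ccc(OCOC)cc1)(c1ccc(OCOC)cc1)c1ccc(OCOC)cc1 | intermediate
14 | ({1,1-bis[4-(methoxymethoxy)phenyl]-3-[4-(methoxymethoxy)phenyl]prop-2-yn-1-yl}oxy)[3-(tert-butyldimethylsilyloxy)prop-1-yn-1-yl]dimethylsilane | COCOc1ccc(C#CC(O[Si](C)(C)C#CCO[Si](C)(C)C(C)(C)C)(c2ccc(OCOC)cc2)c2ccc(OCOC)cc2)cc1 | intermediate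
15 | acetylene | C#C | starting material
16 | 7-{[tert-butyl(dimethyl)silyl]oxymethyl}-1,1-dimethyl-3,3,4-tris[4-(methoxymethoxy)phenyl]-1,3-dihydro-2,1-benzoxasilole | CC(C)(C)[Si](C)(C)OCc1ccc(-c2ccc(OCOC)cc2)c2c1[Si](C)(C)OC2(c1ccc(OCOC)cc1)c1ccc(OCOC)cc1 | intermediate
17 | 2-{hydroxybis[4-(methoxymethoxy)phenyl]methyl}-6-{[tert-butyl(dimethyl)silyl]oxymethyl}-3-[4-(methoxymethoxy)phenyl]phenol | CC(C)(C)[Si](C)(C)OCc1ccc(-c2ccc(OCOC)cc2)c(c1O)C(O)(c1ccc(OCOC)cc1)c1ccc(OCOC)cc1 | intermediate
18 | 2-{hydroxybis[4-(methoxymethoxy)phenyl]methyl}-6-{[tert-butyl(dimethyl)silyl]oxymethyl}-3-[4-(methoxymethoxy)phenyl]phenyl trifluoromethanesulfonate | CC(C)(C)[Si](C)(C)OCc1ccc(-c2ccc(OCOC)cc2)c(c1OS(=O)(=O)C(F)(F)F)C(O)(c1ccc(OCOC)cc1)c1ccc(OCOC)cc1 | intermediate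
19 | {3-{[tert-butyl(dimethyl)silyl]oxymethyl}-6-[4-(methoxymethoxy)phenyl]-2-{[4-(methoxymethoxy)phenyl]ethynyl}phenyl}bis[4-(methoxymethoxy)phenyl]methanol | CC(C)(C)[Si](C)(C)OCc1ccc(-c2ccc(OCOC)cc2)c(c1C#Cc1ccc(OCOC)cc1)C(O)(c1ccc(OCOC)cc1)c1ccc(OCOC)cc1 | intermediate
20 | selaginellin | O=C1C=CC(=C(c2ccc(O)cc2)c2c(-c3ccc(O)cc3)ccc(CO)c2C#Cc2ccc(O)cc2)C=C1 | target

## Step count and least certain steps

Total step count: 11. Longest linear sequence: 9 steps (steps 1, 2, 3, 6, 7, 8, 9, 10, 11).

**Step 7 (key step).** Self-reaction of the diyne or trimerisation of acetylene may outpace the cross-reaction. The cycle may also stall at the rhodacyclopentadiene, because the aryl group on C2 and the silyloxymethyl group on C5 crowd the site where acetylene must insert. At higher temperature the tertiary propargylic C–O bond may ionise. The fallback sets out from 14 and returns to the route at 16. The gas is replaced by vinyl acetate as a liquid acetylene equivalent, used in large excess with a cationic catalyst made from [Rh(cod)2]BF4 and BINAP in CH2Cl2. The alkene inserts into the same rhodacycle, and the cyclohexadienyl acetate F1 (not isolated, racemic; written with the acetate on C4, the C3 regioisomer converging on the same arene) loses acetic acid to give 16. The partner then cannot trimerise to benzene and its concentration is not limited by gas solubility.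

**Step 8.** Protodesilylation at C6 may occur under the basic peroxide, or hydroperoxide may attack the silicon only slowly, since it is flanked by the quaternary carbon and the C5 arm. Loss of water from 17 to an ortho-quinone methide on acidic silica is a further risk. The fallback sets out from 16 and returns at 19. Electrophilic ipso-iododesilylation with NIS and AgF in MeCN, followed by aqueous work-up, should give the aryl iodide F2. Sonogashira coupling of F2 with 5 (PdCl2(PPh3)2, CuI, Et3N, rt) then gives 19 and bypasses 17 and 18. The point to watch is competing ring iodination of the alkoxyarenes.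

**Step 10.** Oxidative addition of the di-ortho-substituted triflate to zerovalent palladium may be slow. Oxidative dimerisation of 5 could then take over, as could addition of the neighbouring tertiary hydroxyl to the new alkyne at the temperature needed. The fallback sets out from 18 and returns at 19. Compound 18 is first coupled with the small alkyne 3, used in excess, to give the silylalkyne F3. The silyl cap is removed (K2CO3, MeOH) to give the terminal alkyne F4. F4 is then coupled with the unhindered iodide 2 at room temperature. The demanding bond is thus made with the least hindered alkyne, and the diarylalkyne is completed under mild conditions.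

**Step 6.** Silylation of the hindered alkoxide 13 by the bulky chlorosilane 11 may be incomplete, 11 may hydrolyse before use, and the tertiary silyl ether of 14 may cleave during isolation. The fallback sets out from 13 (made from 5 and 7 as in step 6) and returns at 14. The order of bond formation at silicon is reversed. Compound 13 is added to an excess of 9 to form the chlorosilyl ether F5 (not isolated), the excess 9 and the solvent are stripped off, and the lithium acetylide 10 is added to form the Si–C bond last. The small dichlorosilane should silylate the hindered alkoxide easily.

## Further compounds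

F1 | step 7 | 7-{[tert-butyl(dimethyl)silyl]oxymethyl}-1,1-dimethyl-3,3,4-tris[4-(methoxymethoxy)phenyl]-1,3,5,6-tetrahydro-2,1-benzoxasilol-6-yl acetate (racemic) | CC(C)(C)[Si](C)(C)OCC1=C2[Si](C)(C)OC(c3ccc(OCOC)cc3)(c3ccc(OCOC)cc3)C2=C(c2ccc(OCOC)cc2)CC1OC(C)=O
F2 | step 8 | {3-{[tert-butyl(dimethyl)silyl]oxymethyl}-2-iodo-6-[4-(methoxymethoxy)phenyl]phenyl}bis[4-(methoxymethoxy)phenyl]methanol | CC(C)(C)[Si](C)(C)OCc1ccc(-c2ccc(OCOC)cc2)c(c1I)C(O)(c1ccc(OCOC)cc1)c1ccc(OCOC)cc1
F3 | step 10 | {3-{[tert-butyl(dimethyl)silyl]oxymethyl}-6-[4-(methoxymethoxy)phenyl]-2-[(trimethylsilyl)ethynyl]phenyl}bis[4-(methoxymethoxy)phenyl]methanol | CC(C)(C)[Si](C)(C)OCc1ccc(-c2ccc(OCOC)cc2)c(c1C#C[Si](C)(C)C)C(O)(c1ccc(OCOC)cc1)c1ccc(OCOC)cc1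
F4 | step 10 | {3-{[tert-butyl(dimethyl)silyl]oxymethyl}-2-ethynyl-6-[4-(methoxymethoxy)phenyl]phenyl}bis[4-(methoxymethoxy)phenyl]methanol | CC(C)(C)[Si](C)(C)OCc1ccc(-c2ccc(OCOC)cc2)c(c1C#C)C(O)(c1ccc(OCOC)cc1)c1ccc(OCOC)cc1
F5 | step 6 | chloro({1,1-bis[4-(methoxymethoxy)phenyl]-3-[4-(methoxymethoxy)phenyl]prop-2-yn-1-yl}oxy)dimethylsilane | C[Si](C)(Cl)OC(C#Cc1ccc(OCOC)cc1)(c1ccc(OCOC)cc1)c1ccc(OCOC)cc1
A1 | alternative 1 | methyl 2-hydroxy-3-{[tert-butyl(diphenyl)silyl]oxymethyl}-6-{4-[tri(propan-2-yl)silyloxy]phenyl}benzoate | COC(=O)c1c(O)c(CO[Si](c2ccccc2)(c2ccccc2)C(C)(C)C)ccc1-c1ccc(O[Si](C(C)C)(C(C)C)C(C)C)cc1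
A2 | alternative 1 | 5-[tert-butyl(diphenyl)silyloxy]-1-methoxy-1,3-bis(trimethylsilyloxy)penta-1,3-diene (mixture of double-bond isomers) | COC(O[Si](C)(C)C)=CC(O[Si](C)(C)C)=CCO[Si](c1ccccc1)(c1ccccc1)C(C)(C)C
A3 | alternative 1 | 1-{4-[tri(propan-2-yl)silyloxy]phenyl}-3-(trimethylsilyloxy)prop-2-en-1-one (double-bond geometry not fixed) | C[Si](C)(C)OC=CC(=O)c1ccc(O[Si](C(C)C)(C(C)C)C(C)C)cc1
A4 | alternative 2 | methyl 3-{bis[4-(methoxymethoxy)phenyl]methyl}-4-[4-(methoxymethoxy)phenyl]-2-{[4-(methoxymethoxy)phenyl]ethynyl}benzoate | COCOc1ccc(C#Cc2c(C(=O)OC)ccc(-c3ccc(OCOC)cc3)c2C(c2ccc(OCOC)cc2)c2ccc(OCOC)cc2)cc1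
A5 | alternative 2 | 2-{bis[4-(methoxymethoxy)phenyl]methyl}-1-iodo-3-[4-(methoxymethoxy)phenyl]benzene | COCOc1ccc(cc1)-c1cccc(I)c1C(c1ccc(OCOC)cc1)c1ccc(OCOC)cc1
A6 | alternative 2 | dimethyl dicarbonate | COC(=O)OC(=O)OC
A7 | alternative 3 | 3,3,4-tris[4-(methoxymethoxy)phenyl]-7-[(methoxymethoxy)methyl]-5,6-dihydro-2-benzofuran-1(3H)-one | COCOCC1=C2C(=O)OC(c3ccc(OCOC)cc3)(c3ccc(OCOC)cc3)C2=C(c2ccc(OCOC)cc2)CC1
A8 | alternative 3 | 5,5-bis[4-(methoxymethoxy)phenyl]-3-[3-(methoxymethoxy)prop-1-en-2-yl]-4-{1-[4-(methoxymethoxy)phenyl]ethenyl}furan-2(5H)-one | COCOCC(=C)C1=C(C(=C)c2ccc(OCOC)cc2)C(c2ccc(OCOC)cc2)(c2ccc(OCOC)cc2)OC1=O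
A9 | alternative 3 | 3,3,4-tris[4-(methoxymethoxy)phenyl]-7-[(methoxymethoxy)methyl]-2-benzofuran-1(3H)-one | COCOCc1ccc(-c2ccc(OCOC)cc2)c2c1C(=O)OC2(c1ccc(OCOC)cc1)c1ccc(OCOC)cc1
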